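The dihydrofuran ring is disconnected at O1–C2, and the C3 methyl group is traced back to the CH2 of a trans-1,2-diarylcyclopropane whose ring A carries a free ortho phenol. One acid-triggered operation protonates that CH2, breaks the C2–CH2 bond and lets the phenol oxygen close onto C2. This gives the ring, the C3 methyl and the 2,3-trans relationship at once, while C3 keeps the configuration set in an asymmetric cyclopropanation. The step exploits that C2 is benzylic to ring B, whose C4′ methoxy group lies para to the C2 attachment, whereas C3 sits on ring A, which bears an ester para to the phenol oxygen and meta to C3.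

Key step: step 7

Remark: CIP analysis of the target gives (2S,3S) with aryl and methyl trans; retention at C3 and anti closure at C2 trace it to the (1R,2R)-cyclopropane.
Remark: in ring A the ester is para to the phenol oxygen and meta to the carbon that bears C3, so it disfavours a C3 cation inductively and by draining the oxygen lone pair; the regiochemical case is argued on that basis.
Remark: the ring A phenol is kept as a MOM ether until after the carbene transfer, because a free O–H would consume base and quench the carbene radical; the hydrazone salt is fragmented without methanolic carbonate, which would threaten the aryl silyl ether.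

Step 1
Reactants: 1 methyl 3-bromo-4-hydroxy-5-methoxybenzoate
Product: 2 methyl 3-bromo-5-methoxy-4-(methoxymethoxy)benzoate
Conditions: MOMCl, iPr2NEt, CH2Cl2, 0 °C to rt
Reagents that add atoms: chloromethyl methyl ether, COCCl
Why: Williamson-type O-alkylation of the acidic phenol by the oxocarbenium-like chloromethyl ether masks the O–H that would otherwise interfere with the base and the carbene radical of step 5.

Step 2
Reactants: 2 methyl 3-bromo-5-methoxy-4-(methoxymethoxy)benzoate; 3 potassium vinyltrifluoroborate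
Product: 4 methyl 3-ethenyl-5-methoxy-4-(methoxymethoxy)benzoate
Conditions: PdCl2(dppf)·CH2Cl2 (3 mol %), Cs2CO3, THF/H2O 9:1, 80 °C
Reagents that add atoms: potassium vinyltrifluoroborate (3), C=C[B-](F)(F)F.[K+]
Why: Suzuki–Miyaura vinylation (oxidative addition into C–Br, transmetalation of the slowly hydrolysed trifluoroborate, reductive elimination) should give the styrene, with the methyl ester and MOM ether tolerating carbonate at this temperature.

Step 3
Reactants: 5 3-hydroxy-4,5-dimethoxybenzaldehyde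
Product: 6 3,4-dimethoxy-5-(triisopropylsilyloxy)benzaldehyde
Conditions: TIPSCl, imidazole, DMF, rt
Reagents that add atoms: chlorotriisopropylsilane, CC(C)[Si](Cl)(C(C)C)C(C)C
Why: Imidazole-mediated O-silylation of the phenol gives an aryl triisopropylsilyl ether that is inert to the acid of steps 6 and 7 and to hydride, MnO2 and amide base later.

Step 4
Reactants: 6 3,4-dimethoxy-5-(triisopropylsilyloxy)benzaldehyde
Product: 7 N′-[(E)-[3,4-dimethoxy-5-(triisopropylsilyloxy)phenyl]methylidene]-4-methylbenzenesulfonohydrazide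
Conditions: TsNHNH2, MeOH, rt
Reagents that add atoms: 4-methylbenzenesulfonohydrazide, Cc1ccc(cc1)S(=O)(=O)NN
Why: Condensation of the aldehyde with the sulfonyl hydrazide should give the stable (E)-tosylhydrazone, the storable Bamford–Stevens precursor of the diazo compound.

Step 5
Reactants: 7 N′-[(E)-[3,4-dimethoxy-5-(triisopropylsilyloxy)phenyl]methylidene]-4-methylbenzenesulfonohydrazide; 4 methyl 3-ethenyl-5-methoxy-4-(methoxymethoxy)benzoate
Product: 10 methyl 3-[(1R,2R)-2-[3,4-dimethoxy-5-(triisopropylsilyloxy)phenyl]cyclopropyl]-5-methoxy-4-(methoxymethoxy)benzoate, via hydrazone sodium salt 8 (not isolated), via aryldiazomethane 9 (not isolated)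
Conditions: 7, NaH, THF, 0 °C, evaporate; then 4, [Co(3,5-DitBu-Xu(2′-Naph)Phyrin)] (chiral amidoporphyrin complex of divalent cobalt, 3 mol %), BnEt3NCl (10 mol %), 1,4-dioxane, 40 °C
Reagents that add atoms: none
Why: Bamford–Stevens fragmentation of the salt releases the aryldiazomethane slowly, and asymmetric metalloradical cyclopropanation (cobalt carbene radical adds to the styrene terminus, then 3-exo-tet radical ring closure) should give the trans cyclopropane, both stereocentres being set by the chiral porphyrin pocket, whose enantiomer is chosen to deliver (1R,2R).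

Step 6
Reactants: 10 methyl 3-[(1R,2R)-2-[3,4-dimethoxy-5-(triisopropylsilyloxy)phenyl]cyclopropyl]-5-methoxy-4-(methoxymethoxy)benzoate
Product: 11 methyl 4-hydroxy-3-methoxy-5-[(1R,2R)-2-[3,4-dimethoxy-5-(triisopropylsilyloxy)phenyl]cyclopropyl]benzoate
Conditions: HCl (aq., 3 equiv), MeOH/THF, 40 °C
Reagents that add atoms: none
Why: Acid-catalysed acetal exchange should remove the MOM group as dimethoxymethane, while the aryl triisopropylsilyl ether is stable to dilute methanolic HCl and the cyclopropane is not protonated in this nucleophilic, weakly ionising medium.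

Step 7
Reactants: 11 methyl 4-hydroxy-3-methoxy-5-[(1R,2R)-2-[3,4-dimethoxy-5-(triisopropylsilyloxy)phenyl]cyclopropyl]benzoate
Product: 12 methyl (2S,3S)-2-[3,4-dimethoxy-5-(triisopropylsilyloxy)phenyl]-7-methoxy-3-methyl-2,3-dihydro-1-benzofuran-5-carboxylate
Conditions: CF3SO3H (10 mol %), (CF3)2CHOH, 0.01 M, 0 °C to rt
Reagents that add atoms: none
Why: Proposed new method: the strong acid in the non-nucleophilic, strongly ionising fluoro alcohol should protonate the cyclopropane at its CH2 corner, the C2–CH2 bond breaks as positive charge builds at C2, and the ring A phenol oxygen bonds to C2, so that CH2 becomes the C3 methyl and O1–C2 closes the dihydrofuran. The closest known reaction type is the Brønsted-acid-catalysed Markovnikov ring-opening hydroarylation and hydroalkoxylation of arylcyclopropanes in hexafluoroisopropanol; intramolecular phenol capture on a 1,2-diarylcyclopropane has not been shown. The ring closes in 5-exo-tet fashion (O onto C2 with the C2–CH2 bond as the exocyclic leaving bond), or by collapse of the open C2 benzylic cation if ionisation runs to completion. C2 is the only new stereocentre and is controlled by C3, which is never ionised: attack anti to the departing CH2 inverts C2 and turns the (1R,2R)-trans cyclopropane into the (2S,3S)-trans product, an open cation closes on the face anti to the C3 methyl, and reversible C2–O ionisation lets the more stable trans isomer accumulate. The step needs cleavage of C2–CH2 and not of C3–CH2 or C2–C3 (the latter would lead to a six-membered flavan); protonation at the least substituted carbon follows the Markovnikov rule for cyclopropanes, and charge is better held at C2 by ring B with its three oxygen donors (C4′ methoxy para) than at C3 on ring A, whose ester is meta to C3 and para to the phenol oxygen. High dilution suppresses intermolecular Friedel–Crafts capture by ring B, and low acid loading and temperature limit E1 loss of the C3 proton, which would erode enantiomeric purity.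

Step 8
Reactants: 12 methyl (2S,3S)-2-[3,4-dimethoxy-5-(triisopropylsilyloxy)phenyl]-7-methoxy-3-methyl-2,3-dihydro-1-benzofuran-5-carboxylate
Product: 13 [(2S,3S)-2-[3,4-dimethoxy-5-(triisopropylsilyloxy)phenyl]-7-methoxy-3-methyl-2,3-dihydro-1-benzofuran-5-yl]methanol
Conditions: iBu2AlH, CH2Cl2, −78 to 0 °C; aq. potassium sodium tartrate
Reagents that add atoms: none
Why: Hydride reduction of the aryl ester through the aldehyde stage should give the benzylic alcohol, the aryl silyl ether and the cyclic benzylic ether being inert and no stereocentre being touched.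

Step 9
Reactants: 13 [(2S,3S)-2-[3,4-dimethoxy-5-(triisopropylsilyloxy)phenyl]-7-methoxy-3-methyl-2,3-dihydro-1-benzofuran-5-yl]methanol
Product: 14 (2S,3S)-2-[3,4-dimethoxy-5-(triisopropylsilyloxy)phenyl]-7-methoxy-3-methyl-2,3-dihydro-1-benzofuran-5-carbaldehyde
Conditions: MnO2 (activated, excess), CH2Cl2, rt
Reagents that add atoms: none
Why: Heterogeneous MnO2 oxidation is selective for the electron-rich primary benzylic alcohol, should stop at the aldehyde and leaves the C2–H and C3–H positions untouched.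

Step 10
Reactants: 14 (2S,3S)-2-[3,4-dimethoxy-5-(triisopropylsilyloxy)phenyl]-7-methoxy-3-methyl-2,3-dihydro-1-benzofuran-5-carbaldehyde; 15 5-(ethylsulfonyl)-1-phenyl-1H-tetrazole
Product: 17 5-[(2S,3S)-7-methoxy-3-methyl-5-[(E)-prop-1-en-1-yl]-2,3-dihydro-1-benzofuran-2-yl]-2,3-dimethoxyphenol, via silyl ether of the target 16 (not isolated)
Conditions: KN(SiMe3)2, DME, −60 °C to rt; then Bu4NF, THF, rt
Reagents that add atoms: 5-(ethylsulfonyl)-1-phenyl-1H-tetrazole (15), CCS(=O)(=O)c1nnnn1c1ccccc1
Why: Julia–Kocienski olefination (addition of the metalated sulfone to the non-enolisable aldehyde, Smiles rearrangement, anti elimination of SO2 and tetrazolate) should give the conjugated (E)-propenyl group, and fluoride then cleaves the aryl Si–O bond in the same flask without touching alkene or stereocentres.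

Compound list
1 | methyl 3-bromo-4-hydroxy-5-methoxybenzoate | COC(=O)c1cc(Br)c(O)c(OC)c1 | starting material
2 | methyl 3-bromo-5-methoxy-4-(methoxymethoxy)benzoate | COC(=O)c1cc(Br)c(OCOC)c(OC)c1 | intermediate
3 | potassium vinyltrifluoroborate | C=C[B-](F)(F)F.[K+] | starting material
4 | methyl 3-ethenyl-5-methoxy-4-(methoxymethoxy)benzoate | COC(=O)c1cc(OC)c(OCOC)c(C=C)c1 | intermediate
5 | 3-hydroxy-4,5-dimethoxybenzaldehyde | O=Cc1cc(O)c(OC)c(OC)c1 | starting material
6 | 3,4-dimethoxy-5-(triisopropylsilyloxy)benzaldehyde | O=Cc1cc(O[Si](C(C)C)(C(C)C)C(C)C)c(OC)c(OC)c1 | intermediate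
7 | N′-[(E)-[3,4-dimethoxy-5-(triisopropylsilyloxy)phenyl]methylidene]-4-methylbenzenesulfonohydrazide | Cc1ccc(cc1)S(=O)(=O)N/N=C/c1cc(O[Si](C(C)C)(C(C)C)C(C)C)c(OC)c(OC)c1 | intermediate
8 | sodium salt of tosylhydrazone 7 | Cc1ccc(cc1)S(=O)(=O)[N-]/N=C/c1cc(O[Si](C(C)C)(C(C)C)C(C)C)c(OC)c(OC)c1.[Na+] | intermediate (not isolated)
9 | 5-(diazomethyl)-1,2-dimethoxy-3-(triisopropylsilyloxy)benzene | [N-]=[N+]=Cc1cc(O[Si](C(C)C)(C(C)C)C(C)C)c(OC)c(OC)c1 | intermediate (not isolated)
10 | methyl 3-[(1R,2R)-2-[3,4-dimethoxy-5-(triisopropylsilyloxy)phenyl]cyclopropyl]-5-methoxy-4-(methoxymethoxy)benzoate | COC(=O)c1cc(OC)c(OCOC)c(c1)[C@@H]1C[C@H]1c1cc(O[Si](C(C)C)(C(C)C)C(C)C)c(OC)c(OC)c1 | intermediate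
11 | methyl 4-hydroxy-3-methoxy-5-[(1R,2R)-2-[3,4-dimethoxy-5-(triisopropylsilyloxy)phenyl]cyclopropyl]benzoate | COC(=O)c1cc(OC)c(O)c(c1)[C@@H]1C[C@H]1c1cc(O[Si](C(C)C)(C(C)C)C(C)C)c(OC)c(OC)c1 | intermediate
12 | methyl (2S,3S)-2-[3,4-dimethoxy-5-(triisopropylsilyloxy)phenyl]-7-methoxy-3-methyl-2,3-dihydro-1-benzofuran-5-carboxylate | COC(=O)c1cc(OC)c2c(c1)[C@H](C)[C@@H](c1cc(O[Si](C(C)C)(C(C)C)C(C)C)c(OC)c(OC)c1)O2 | intermediate
13 | [(2S,3S)-2-[3,4-dimethoxy-5-(triisopropylsilyloxy)phenyl]-7-methoxy-3-methyl-2,3-dihydro-1-benzofuran-5-yl]methanol | OCc1cc(OC)c2c(c1)[C@H](C)[C@@H](c1cc(O[Si](C(C)C)(C(C)C)C(C)C)c(OC)c(OC)c1)O2 | intermediate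
14 | (2S,3S)-2-[3,4-dimethoxy-5-(triisopropylsilyloxy)phenyl]-7-methoxy-3-methyl-2,3-dihydro-1-benzofuran-5-carbaldehyde | O=Cc1cc(OC)c2c(c1)[C@H](C)[C@@H](c1cc(O[Si](C(C)C)(C(C)C)C(C)C)c(OC)c(OC)c1)O2 | intermediate
15 | 5-(ethylsulfonyl)-1-phenyl-1H-tetrazole | CCS(=O)(=O)c1nnnn1c1ccccc1 | starting material
16 | (2S,3S)-2-[3,4-dimethoxy-5-(triisopropylsilyloxy)phenyl]-7-methoxy-3-methyl-5-[(E)-prop-1-en-1-yl]-2,3-dihydro-1-benzofuran | C/C=C/c1cc(OC)c2c(c1)[C@H](C)[C@@H](c1cc(O[Si](C(C)C)(C(C)C)C(C)C)c(OC)c(OC)c1)O2 | intermediate (not isolated)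
17 | 5-[(2S,3S)-7-methoxy-3-methyl-5-[(E)-prop-1-en-1-yl]-2,3-dihydro-1-benzofuran-2-yl]-2,3-dimethoxyphenol (CNP0299956.1) | C/C=C/c1cc(OC)c2c(c1)[C@H](C)[C@@H](c1cc(O)c(OC)c(OC)c1)O2 | target

Total step count: 10.
Longest linear sequence: 8 steps (from 1 through steps 1, 2, 5, 6, 7, 8, 9, 10; the branch from 5 through steps 3 to 10 is equally long).

Steps most likely to fail

Step 7. The cyclopropane may open at the wrong bond (C2–C3 towards a flavan, or C3–CH2), ring B may capture the cation intermolecularly, or reversible E1 loss of the C3 proton may erode enantiomeric purity. The fallback uses known chemistry, sets out from 6 and 2 and comes back at 12. EtMgBr (THF, 0 °C) should add to 6 to give 1-[3,4-dimethoxy-5-(triisopropylsilyloxy)phenyl]propan-1-ol F1. Dess–Martin periodinane then gives 1-[3,4-dimethoxy-5-(triisopropylsilyloxy)phenyl]propan-1-one F2, and PhNMe3Br3 (THF, 0 °C) gives racemic 2-bromo-1-[3,4-dimethoxy-5-(triisopropylsilyloxy)phenyl]propan-1-one F3. Bromide 2 is converted by Br/Mg exchange (iPrMgCl·LiCl, THF, −15 °C) and ZnCl2 into methyl 3-(chlorozincio)-5-methoxy-4-(methoxymethoxy)benzoate F4. A stereoconvergent nickel-catalysed Negishi α-arylation of the racemic bromo ketone (NiCl2·glyme, chiral pybox ligand chosen for the S product, glyme/THF, −30 °C) should set the future C3 stereocentre in methyl 3-[(2S)-1-[3,4-dimethoxy-5-(triisopropylsilyloxy)phenyl]-1-oxopropan-2-yl]-5-methoxy-4-(methoxymethoxy)benzoate F5. NaBH4 (MeOH, −20 °C) gives methyl 3-[(2S)-1-hydroxy-1-[3,4-dimethoxy-5-(triisopropylsilyloxy)phenyl]propan-2-yl]-5-methoxy-4-(methoxymethoxy)benzoate F6 as carbinol epimers. HCl/MeOH removes the MOM group to give methyl 4-hydroxy-3-[(2S)-1-hydroxy-1-[3,4-dimethoxy-5-(triisopropylsilyloxy)phenyl]propan-2-yl]-5-methoxybenzoate F7. Catalytic TsOH in CH2Cl2 then closes the ring by SN1 dehydrative etherification at the ring B benzylic carbon, both epimers converging on trans 12.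

Step 5. The porphyrin pocket may give insufficient enantio- or diastereocontrol with this trioxygenated diazo donor, or carbene dimerisation may outpace capture by the alkene. The fallback sets out from 6, uses the arylzinc F4 made from 2 as above, and comes back at 10. Wittig methylenation (Ph3PCH3Br, KOtBu, THF) of 6 should give 5-ethenyl-1,2-dimethoxy-3-(triisopropylsilyloxy)benzene F8. Asymmetric cyclopropanation with tert-butyl diazoacetate under CuOTf and 2,2′-(propane-2,2-diyl)bis(4-tert-butyl-4,5-dihydrooxazole) (monovalent copper, ligand enantiomer chosen for the 1R,2R ester) gives tert-butyl (1R,2R)-2-[3,4-dimethoxy-5-(triisopropylsilyloxy)phenyl]cyclopropane-1-carboxylate F9. CF3CO2H cleaves the ester to (1R,2R)-2-[3,4-dimethoxy-5-(triisopropylsilyloxy)phenyl]cyclopropane-1-carboxylic acid F10. N-Hydroxyphthalimide with N,N′-diisopropylcarbodiimide gives 1,3-dioxoisoindolin-2-yl (1R,2R)-2-[3,4-dimethoxy-5-(triisopropylsilyloxy)phenyl]cyclopropane-1-carboxylate F11. Nickel-catalysed decarboxylative Negishi arylation with F4 (NiCl2·glyme, 4,4′-di-tert-butyl-2,2′-bipyridine, THF/DMF, rt) should then give 10; the ring B carbon keeps its configuration and the cyclopropyl radical is arylated trans to it.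

Step 10. The Smiles rearrangement and elimination sequence may give incomplete E selectivity with an aromatic aldehyde, leaving a Z isomer that is hard to separate. The fallback sets out from 14 and comes back at 16. Takai–Utimoto ethylidenation with CH3CHI2 and CrCl2 (THF, rt) should form the (E)-propenyl group through a geminal dichromium reagent, and 16 is then desilylated with Bu4NF as in step 10.

Further compounds
F1 | step 7 | 1-[3,4-dimethoxy-5-(triisopropylsilyloxy)phenyl]propan-1-ol | CCC(O)c1cc(O[Si](C(C)C)(C(C)C)C(C)C)c(OC)c(OC)c1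
F2 | step 7 | 1-[3,4-dimethoxy-5-(triisopropylsilyloxy)phenyl]propan-1-one | CCC(=O)c1cc(O[Si](C(C)C)(C(C)C)C(C)C)c(OC)c(OC)c1
F3 | step 7 | 2-bromo-1-[3,4-dimethoxy-5-(triisopropylsilyloxy)phenyl]propan-1-one (racemic) | CC(Br)C(=O)c1cc(O[Si](C(C)C)(C(C)C)C(C)C)c(OC)c(OC)c1
F4 | step 7 | methyl 3-(chlorozincio)-5-methoxy-4-(methoxymethoxy)benzoate | COC(=O)c1cc([Zn]Cl)c(OCOC)c(OC)c1
F5 | step 7 | methyl 3-[(2S)-1-[3,4-dimethoxy-5-(triisopropylsilyloxy)phenyl]-1-oxopropan-2-yl]-5-methoxy-4-(methoxymethoxy)benzoate | COC(=O)c1cc(OC)c(OCOC)c(c1)[C@H](C)C(=O)c1cc(O[Si](C(C)C)(C(C)C)C(C)C)c(OC)c(OC)c1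
F6 | step 7 | methyl 3-[(2S)-1-hydroxy-1-[3,4-dimethoxy-5-(triisopropylsilyloxy)phenyl]propan-2-yl]-5-methoxy-4-(methoxymethoxy)benzoate (carbinol epimers) | COC(=O)c1cc(OC)c(OCOC)c(c1)[C@H](C)C(O)c1cc(O[Si](C(C)C)(C(C)C)C(C)C)c(OC)c(OC)c1
F7 | step 7 | methyl 4-hydroxy-3-[(2S)-1-hydroxy-1-[3,4-dimethoxy-5-(triisopropylsilyloxy)phenyl]propan-2-yl]-5-methoxybenzoate (carbinol epimers) | COC(=O)c1cc(OC)c(O)c(c1)[C@H](C)C(O)c1cc(O[Si](C(C)C)(C(C)C)C(C)C)c(OC)c(OC)c1
F8 | step 5 | 5-ethenyl-1,2-dimethoxy-3-(triisopropylsilyloxy)benzene | C=Cc1cc(O[Si](C(C)C)(C(C)C)C(C)C)c(OC)c(OC)c1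
F9 | step 5 | tert-butyl (1R,2R)-2-[3,4-dimethoxy-5-(triisopropylsilyloxy)phenyl]cyclopropane-1-carboxylate | CC(C)(C)OC(=O)[C@@H]1C[C@H]1c1cc(O[Si](C(C)C)(C(C)C)C(C)C)c(OC)c(OC)c1
F10 | step 5 | (1R,2R)-2-[3,4-dimethoxy-5-(triisopropylsilyloxy)phenyl]cyclopropane-1-carboxylic acid | OC(=O)[C@@H]1C[C@H]1c1cc(O[Si](C(C)C)(C(C)C)C(C)C)c(OC)c(OC)c1
F11 | step 5 | 1,3-dioxoisoindolin-2-yl (1R,2R)-2-[3,4-dimethoxy-5-(triisopropylsilyloxy)phenyl]cyclopropane-1-carboxylate | O=C(ON1C(=O)c2ccccc2C1=O)[C@@H]1C[C@H]1c1cc(O[Si](C(C)C)(C(C)C)C(C)C)c(OC)c(OC)c1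
F0 | step 10 | none | none
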